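**Retrosynthetic overview**
1. The target comes from the bis(benzyl ether) acid by double O‑debenzylation (H2, Pd/C).
2. Key disconnection: the aryl C6–CH2 bond, made by a new carboxylate‑directed, linear‑selective ortho‑C–H hydroarylation of 13‑methyltetradec‑1‑ene by 2,4‑bis(benzyloxy)‑5‑methylbenzoic acid.
3. That acid comes from 4‑methylresorcinol by Kolbe–Schmitt carboxylation, perbenzylation and ester hydrolysis.
4. The alkene comes from Cu‑catalysed coupling of isobutylmagnesium bromide with 11‑bromoundec‑1‑ene.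
5. Rings: none is formed; the single benzene ring is bought as 4‑methylresorcinol.

Assumption: the target SMILES has no stereocentre and no stereogenic double bond, so it is one achiral compound and "single enantiomer" requires no stereocontrol.

**Route**

Step 1
Reactants: 1 isobutylmagnesium bromide (2‑methylpropylmagnesium bromide, commercial solution); 2 11‑bromoundec‑1‑ene
Product: 3 13‑methyltetradec‑1‑ene
Conditions: 1 (1.3 equiv), Li2CuCl4 (3 mol %), THF, −10 °C → rt, 3 h
Reagents that add atoms: none
Why: Kochi‑type Cu‑catalysed sp3–sp3 cross‑coupling of a primary alkyl Grignard with a primary alkyl bromide is fast at low temperature and leaves the remote terminal alkene untouched, giving the iso‑branched C15 chain in one step.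

Step 2
Reactants: 4 4‑methylresorcinol (4‑methylbenzene‑1,3‑diol)
Product: 6 2,4‑dihydroxy‑5‑methylbenzoic acid, via potassium 2,4‑dihydroxy‑5‑methylbenzoate 5 (not isolated)
Conditions: KHCO3 (5 equiv), CO2 (1 atm), H2O, 100 °C, 4 h; then conc. HCl to pH 1, 0 °C
Reagents that add atoms: carbon dioxide, O=C=O
Why: Kolbe–Schmitt carboxylation of the resorcinolate goes to the ring position ortho to one OH and para to the other (C6 of 4), because the other such site carries the methyl group and the doubly ortho C2 site gives only the less stable, reversibly formed 2,6‑dihydroxy acid.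

Step 3
Reactants: 6 2,4‑dihydroxy‑5‑methylbenzoic acid
Product: 7 benzyl 2,4‑bis(benzyloxy)‑5‑methylbenzoate
Conditions: BnBr (3.6 equiv), K2CO3 (4.5 equiv), DMF, 60 °C, 16 h
Reagents that add atoms: benzyl bromide, BrCc1ccccc1
Why: Williamson O‑alkylation of both phenoxides and SN2 esterification of the carboxylate mask all three acidic groups, and heating overcomes the hydrogen‑bonded 2‑OH.

Step 4
Reactants: 7 benzyl 2,4‑bis(benzyloxy)‑5‑methylbenzoate
Product: 9 2,4‑bis(benzyloxy)‑5‑methylbenzoic acid, via potassium 2,4‑bis(benzyloxy)‑5‑methylbenzoate 8 (not isolated)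
Conditions: KOH (5 equiv), THF/MeOH/H2O (2:2:1), 65 °C, 6 h; then 1 M HCl, 0 °C
Reagents that add atoms: potassium hydroxide, [K+].[OH-]
Why: Saponification (BAc2) cleaves only the benzyl ester because aryl benzyl ethers are inert to hydroxide, and acidification frees the carboxylic acid that directs step 5.

Step 5
Reactants: 9 2,4‑bis(benzyloxy)‑5‑methylbenzoic acid; 3 13‑methyltetradec‑1‑ene
Product: 10 4,6‑bis(benzyloxy)‑3‑methyl‑2‑(13‑methyltetradecyl)benzoic acid
Conditions: 3 (2.5 equiv), [Ru(O2CMes)2(p‑cymene)] (7.5 mol %), PhMe, 100 °C, Ar, 24 h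
Reagents that add atoms: none
Why: Proposed new method: a redox‑neutral, carboxylate‑directed, anti‑Markovnikov ortho‑C–H hydroarylation of an unactivated α‑olefin by a free, electron‑rich benzoic acid at a C–H flanked by a methyl group, which to my knowledge has not been shown — carboxylate exchange binds 9 to Ru(II), mesitoate‑assisted concerted metalation–deprotonation can only take place at C6–H (the other ortho position carries OBn) to give a five‑membered ruthenalactone, the 1‑alkene inserts with the aryl group going to the unhindered terminal CH2 (Ru on the internal carbon, seven‑membered chelate), and protonation of the Ru–C bond by free acid releases linear 10 and regenerates the Ru(II) carboxylate, while the absence of an oxidant lets any Ru–H from β‑hydride elimination re‑insert; the closest known reaction types are Ru(II)/carboxylate‑catalysed linear hydroarylation of unactivated alkenes directed by pyridines and carboxylate‑directed Ru(II) ortho‑alkylation of benzoic acids with acrylates or maleimides, and no stereocentre is formed.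

Step 6
Reactants: 10 4,6‑bis(benzyloxy)‑3‑methyl‑2‑(13‑methyltetradecyl)benzoic acid
Product: 11 4,6‑dihydroxy‑3‑methyl‑2‑(13‑methyltetradecyl)benzoic acid (= 2,4‑dihydroxy‑5‑methyl‑6‑(13‑methyltetradecyl)benzoic acid)
Conditions: H2 (1 atm), 10% Pd/C, EtOAc/MeOH (1:1), rt, 4 h
Reagents that add atoms: none
Why: Pd‑catalysed hydrogenolysis of the two aryl benzyl ethers is neutral and runs at room temperature, so the decarboxylation‑prone 6‑alkyl‑β‑resorcylic acid is freed without acid or heat, and any ortho‑alkenyl by‑product carried over from step 5 is saturated to the same chain.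

**Compound list**
1 | isobutylmagnesium bromide (2‑methylpropylmagnesium bromide) | CC(C)C[Mg]Br | starting material
2 | 11‑bromoundec‑1‑ene | C=CCCCCCCCCCBr | starting material
3 | 13‑methyltetradec‑1‑ene | C=CCCCCCCCCCCC(C)C | intermediate
4 | 4‑methylresorcinol (4‑methylbenzene‑1,3‑diol) | Cc1ccc(O)cc1O | starting material
5 | potassium 2,4‑dihydroxy‑5‑methylbenzoate | Cc1cc(C(=O)[O-])c(O)cc1O.[K+] | intermediate
6 | 2,4‑dihydroxy‑5‑methylbenzoic acid | Cc1cc(C(=O)O)c(O)cc1O | intermediate
7 | benzyl 2,4‑bis(benzyloxy)‑5‑methylbenzoate | Cc1cc(C(=O)OCc2ccccc2)c(OCc3ccccc3)cc1OCc4ccccc4 | intermediate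
8 | potassium 2,4‑bis(benzyloxy)‑5‑methylbenzoate | Cc1cc(C(=O)[O-])c(OCc2ccccc2)cc1OCc3ccccc3.[K+] | intermediate
9 | 2,4‑bis(benzyloxy)‑5‑methylbenzoic acid | Cc1cc(C(=O)O)c(OCc2ccccc2)cc1OCc3ccccc3 | intermediate
10 | 4,6‑bis(benzyloxy)‑3‑methyl‑2‑(13‑methyltetradecyl)benzoic acid | Cc1c(OCc2ccccc2)cc(OCc3ccccc3)c(C(=O)O)c1CCCCCCCCCCCCC(C)C | intermediate
11 | 4,6‑dihydroxy‑3‑methyl‑2‑(13‑methyltetradecyl)benzoic acid (achiral) | Cc1c(O)cc(O)c(C(=O)O)c1CCCCCCCCCCCCC(C)C | target

**Totals and risks**
Total step count: 6. Longest linear sequence: 5 steps (4 → 6 → 7 → 9 → 10 → 11, steps 2–6); step 1 is a one‑step side branch.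

Three steps most likely to fail:

1. Step 5 (the new hydroarylation). Risks: slow insertion of an unactivated alkene into a buttressed, weakly chelated aryl–Ru bond, isomerisation of 3 to unreactive internal alkenes, and protodecarboxylation of electron‑rich 9 or 10.
   Fallback, known chemistry only, setting out from 1 and coming back at 11: the ring is built around the chain by the established diketo‑dioxinone cycloaromatisation instead of alkylating a finished arene.
   - Grignard 1 (2.5 equiv; the first equivalent only deprotonates the acid) is coupled with commercial 12‑bromododecanoic acid (cat. Li2CuCl4, THF, −20 °C → rt, acid work‑up) to give 14‑methylpentadecanoic acid F1.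
   - Oxalyl chloride/cat. DMF in CH2Cl2 converts F1 into 14‑methylpentadecanoyl chloride F2.
   - Separately, the lithium dienolate of commercial 2,2,6‑trimethyl‑4H‑1,3‑dioxin‑4‑one (LiHMDS, THF, −78 °C) is C‑acylated with propionyl chloride to give 2,2‑dimethyl‑6‑(2‑oxobutyl)‑4H‑1,3‑dioxin‑4‑one F3.
   - The dianion of F3 (LDA, 2.1 equiv, THF, −78 °C) is acylated at the ethyl‑ketone α‑carbon by F2 to give 6‑(3,17‑dimethyl‑2,4‑dioxooctadecyl)‑2,2‑dimethyl‑4H‑1,3‑dioxin‑4‑one F4.
   - Et3N in CH2Cl2 at rt effects the intramolecular aldol–dehydration–aromatisation to 7‑hydroxy‑2,2,6‑trimethyl‑5‑(13‑methyltetradecyl)‑4H‑1,3‑benzodioxin‑4‑one F5.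
   - KOH in aqueous DMSO (60 °C, then cold dilute HCl) opens the acetonide lactone to 11.

2. Step 2 (Kolbe–Schmitt). Risks: incomplete conversion, some 2,6‑dihydroxy isomer, decarboxylation on work‑up.
   Fallback, setting out from 4 and coming back at 9 (it also replaces steps 3 and 4): the carbon is introduced as a formyl group and oxidised after protection.
   - Vilsmeier–Haack formylation of 4 (POCl3, DMF, MeCN, 0 °C → rt, then H2O) gives 2,4‑dihydroxy‑5‑methylbenzaldehyde F6 with the same para‑to‑OH selectivity.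
   - BnBr/K2CO3 in DMF at 60 °C gives 2,4‑bis(benzyloxy)‑5‑methylbenzaldehyde F7.
   - Pinnick oxidation (NaClO2, NaH2PO4, 2‑methylbut‑2‑ene, t‑BuOH/H2O, rt) gives 9.

3. Step 1 (Cu‑catalysed sp3–sp3 coupling). Risks: Grignard homocoupling, reduction or elimination of 2, hard separation of hydrocarbon by‑products from 3.
   Fallback, setting out from 1 and coming back at 3: the C–C bond is made by carbonyl addition and the oxygen is then removed.
   - 1 is added to commercial undec‑10‑enal (THF, 0 °C, aq. NH4Cl quench) to give 13‑methyltetradec‑1‑en‑11‑ol F8.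
   - TsCl/pyridine/cat. DMAP gives 13‑methyltetradec‑1‑en‑11‑yl 4‑methylbenzenesulfonate F9.
   - LiEt3BH (THF, 0 °C → rt) displaces the tosylate by hydride to give 3; the transient stereocentre disappears.

**Further compounds**
F1 | step 5 | 14‑methylpentadecanoic acid | CC(C)CCCCCCCCCCCCC(=O)O
F2 | step 5 | 14‑methylpentadecanoyl chloride | CC(C)CCCCCCCCCCCCC(=O)Cl
F3 | step 5 | 2,2‑dimethyl‑6‑(2‑oxobutyl)‑4H‑1,3‑dioxin‑4‑one | CCC(=O)CC1=CC(=O)OC(C)(C)O1
F4 | step 5 | 6‑(3,17‑dimethyl‑2,4‑dioxooctadecyl)‑2,2‑dimethyl‑4H‑1,3‑dioxin‑4‑one (racemic, enolisable centre) | CC(C)CCCCCCCCCCCCC(=O)C(C)C(=O)CC1=CC(=O)OC(C)(C)O1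
F5 | step 5 | 7‑hydroxy‑2,2,6‑trimethyl‑5‑(13‑methyltetradecyl)‑4H‑1,3‑benzodioxin‑4‑one | Cc1c(O)cc2OC(C)(C)OC(=O)c2c1CCCCCCCCCCCCC(C)C
F6 | step 2 | 2,4‑dihydroxy‑5‑methylbenzaldehyde | Cc1cc(C=O)c(O)cc1O
F7 | step 2 | 2,4‑bis(benzyloxy)‑5‑methylbenzaldehyde | Cc1cc(C=O)c(OCc2ccccc2)cc1OCc3ccccc3
F8 | step 1 | 13‑methyltetradec‑1‑en‑11‑ol (racemic) | C=CCCCCCCCCC(O)CC(C)C
F9 | step 1 | 13‑methyltetradec‑1‑en‑11‑yl 4‑methylbenzenesulfonate (racemic) | C=CCCCCCCCCC(OS(=O)(=O)c1ccc(C)cc1)CC(C)C
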